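## The problem

Compound 18 is a depside in which two benzene rings are joined only by an aryl ester between the carboxyl carbon C7 on ring A (C1–C6) and the oxygen on C4' of ring B (C1'–C6'). It has no stereocentre, so nothing has to be controlled in space and the whole task lies in substitution pattern and functional-group tolerance. Ring A carries five substituents (C1 acyl, C2 OMe, C3 CH2OH, C4 OMe, C6 Me) and ring B five more (C1' CO2H, C2' OH, C3' Me, C4' O-acyl, C6' Me). The ester is hindered on both sides, since C7 sits between the C2 methoxy and C6 methyl groups and O4' lies next to the C3' methyl group, so joining a finished acid to a finished phenol is slow and the ester, once made, is the bond most easily lost to base or nucleophiles. The two oxygens of ring B must be told apart, O4' acylated and O2' free. The C3 hydroxymethyl group lies between two methoxy groups and ionizes readily in acid, and the salicylic acid of ring B decarboxylates on heating, so the last steps must be mild and neither acidic nor hydrolytic. The enabling feature is that O2'–C2'–C3'(Me)–C4'–O4' is a masked 2-methylcyclohexane-1,3-dione and C1'(CO2H)–C6'(Me) is the triple bond of but-2-ynoic acid, so that ring B is the dione less two CH2 groups plus the ynoate and O4' can be acylated as an enolate oxygen before ring B is aromatic.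

## Retrosynthesis

**Unmasking.** Target 18 is taken back to the allyl ester 17 and then to the bis-silyl ether 16; only O–allyl and O–Si bonds are cut. Saponification is excluded by the depside ester and strong acid by the C3 benzylic alcohol. Hydrogenolysis of a benzyl ester is held in reserve only, because the C3 benzylic C–O bond is itself activated. Fluoride for the silyl ethers and zerovalent palladium for the allyl ester are the mildest pair available.

**Ring B.** In 16 the bonds C1'–C2' and C5'–C6' are cut and a two-carbon bridge is restored between C2' and C5'. This leads through the bicyclo[2.2.2]octadiene 15 to the dienyl ester 12 and allyl but-2-ynoate 14. Cutting the ester O4'–C7 first would instead call for a pentasubstituted ring B phenol that cannot be bought, a way to distinguish O2' from O4', and a doubly hindered esterification. The cycloaddition cut delivers ring B with the ester already in place and the oxygens already different. The forward reaction must be regioselective and must spare an enol ester, two silyl ethers and an allyl ester at high temperature.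

**Enol ester.** Diene 12 is cut at O4'–C7 into the potassium dienolate 11, formed from the silyloxy enone 10, and the acid chloride 8. The hindered ester is thus made from a reactive enolate oxygen. The order, silylation first and enolate acylation second, decides which oxygen becomes O2' and which O4'. The forward step needs kinetic deprotonation at the alpha' carbon and acylation on oxygen, not carbon.

**Small pieces.** Enone 10 comes from 2-methylcyclohexane-1,3-dione 9 by O-silylation; the dione is symmetric, so there is no regiochemical question. Ester 14 comes from but-2-ynoic acid 13 by O-allylation.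

**Ring A.** Acid chloride 8 comes from acid 7, whose C1–C7 bond is cut by carboxylation of the aryllithium 6; 6 comes from bromide 5, and 5 from the silyl ether 4 by bromination. Ether 4 is symmetric, so its two free ring positions are equivalent and only one bromide can form. Ether 4 comes from alcohol 3, whose C3–CH2OH bond is cut by hydroxymethylation of aryllithium 2; 2 arises from 3,5-dimethoxytoluene 1 by lithiation between the two methoxy groups. Starting from a ring A that already carries the carboxyl group would instead require a choice between C3 and C5; here each substitution has only one possible site.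

## Roads not taken

Alternative 1: Ring A itself would be cut at C1–C6 and C3–C4, so that tert-butyl acetoacetate A1 and ethyl crotonate A2 are the precursors.
- Forward key step: with KOtBu the enolate of A1 adds to A2 in a Michael reaction and a Claisen-type ring closure follows, giving racemic tert-butyl trans-6-methyl-2,4-dioxocyclohexane-1-carboxylate A3. A3 would then be dehydrogenated, O-methylated, functionalized at C3 and joined to ring B by esterification.
- Merits: the annulation is classical, cheap and scalable, with no regiochemical question. In reliability of the key step this road is better than the one chosen.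
- Weak points: the carbons it assembles are those of 2,4-dimethoxy-6-methylbenzoic acid A4, and A4 is, like arene 1, an article of commerce. The two stereocentres of A3 are made only to be destroyed. After aromatization every hard problem remains: C3 against C5 selectivity, acid cleavage of the tert-butyl ester, a doubly hindered esterification, and ring B with its two oxygens to be distinguished.
- Comparison: against the greater reliability of this annulation, the chosen plan sets that its key step builds ring B, the ring with no purchasable equivalent, and fixes the ester and the oxygen differentiation in the same operation.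

Alternative 2: Ring A would be cut at C1–C2, C2–C3 and C4–C5, a Danheiser benzannulation.
- Forward key step: the diazo ketone benzyl 2-(benzyloxy)-4-{[(2E)-5-diazo-3-methyl-4-oxopent-2-enoyl]oxy}-3,6-dimethylbenzoate A5 is the substrate. A5 is irradiated to a vinylketene by photochemical Wolff rearrangement. The alkyne partner is 1-methoxy-3-[(triisopropylsilyl)oxy]prop-1-yne A6; on heating with A6 the ketene undergoes [2+2] addition, four-electron ring opening and six-electron ring closure. The product is the phenol benzyl 2-(benzyloxy)-4-[(2-hydroxy-4-methoxy-6-methyl-3-{[(triisopropylsilyl)oxy]methyl}benzoyl)oxy]-3,6-dimethylbenzoate A7.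
- Merits: ring A forms with every substituent placed by connectivity, not by orbital control, and the ester bond is made on an unhindered unsaturated acid. In regiochemical certainty it is as good as or better than the chosen plan.
- Weak points: the ring B phenol benzyl 2-(benzyloxy)-4-hydroxy-3,6-dimethylbenzoate A8 must first be made, and A8 needs several steps with its own oxygen differentiation. A5 needs diazoalkane chemistry and A6 is a sensitive ynol ether. The C2 hydroxyl of A7 must still be methylated beside the aryl ester, and two benzyl groups must be removed by hydrogenolysis next to the activated benzylic C–O bond of ring A.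
- Comparison: the chosen plan sets against it that no separate ring B synthesis is needed, the starting materials are commodity chemicals, the key step is a simple thermal reaction, and no methylation or hydrogenolysis follows it.

Alternative 3: Only C1–C7 and C7–O4' would be cut, by a three-component carbonylative coupling.
- Forward key step: the aryl iodide 3-iodo-2,6-dimethoxy-4-methylbenzaldehyde A9 combines with carbon monoxide and tert-butyl 2,4-dihydroxy-3,6-dimethylbenzoate A10 under Pd(OAc)2, Xantphos and triethylamine. The product is tert-butyl 4-[(3-formyl-2,4-dimethoxy-6-methylbenzoyl)oxy]-2-hydroxy-3,6-dimethylbenzoate A11. A11 would then need reduction of the formyl group and cleavage of the tert-butyl ester.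
- Merits: it is the shortest on paper and is catalytic, it needs no acid chloride or strong base, and the chelated 2'-hydroxyl leaves the 4'-hydroxyl as the nucleophile. In step count it is better than the chosen plan.
- Weak points: the acylpalladium intermediate formed from A9 is flanked by methyl and methoxy groups and must be captured by a hindered, weakly nucleophilic phenol. The aryl ester product can itself transfer its acyl group under the basic conditions. Removal of the tert-butyl ester needs strong acid, which endangers the C3 benzylic alcohol and the salicylic acid. A10 is not purchasable and would most simply be made by the very benzannulation chosen here.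
- Comparison: against the shorter count the chosen plan sets bond formations of well-known classes at every hindered position and an acid-free end game.

Key step: step 9

## Route

Step 1
Reactants: 1 3,5-dimethoxytoluene
Product: 3 (2,6-dimethoxy-4-methylphenyl)methanol, via aryllithium 2 (not isolated)
Conditions: n-BuLi, TMEDA, THF, 0 °C to rt; (CH2O)n, 0 °C to rt; then H2O
Reagents that add atoms: formaldehyde (from paraformaldehyde), C=O
Why: Directed ortho-metalation: the two methoxy groups together direct n-BuLi to the carbon between them, and the aryllithium adds to formaldehyde released from paraformaldehyde (hydroxymethylation of an aryllithium).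

Step 2
Reactants: 3 (2,6-dimethoxy-4-methylphenyl)methanol
Product: 4 [(2,6-dimethoxy-4-methylphenyl)methoxy]triisopropylsilane
Conditions: TIPSCl, imidazole, DMF, rt
Reagents that add atoms: triisopropylsilyl chloride, CC(C)[Si](Cl)(C(C)C)C(C)C
Why: Standard silylation of a primary alcohol; the bulky silyl group is chosen to withstand n-BuLi, the acid chloride stage, the amide base and prolonged heating.

Step 3
Reactants: 4 [(2,6-dimethoxy-4-methylphenyl)methoxy]triisopropylsilane
Product: 5 [(3-bromo-2,6-dimethoxy-4-methylphenyl)methoxy]triisopropylsilane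
Conditions: NBS (1.0 equiv), MeCN, 0 °C, dark
Reagents that add atoms: N-bromosuccinimide, O=C1CCC(=O)N1Br
Why: Electrophilic aromatic bromination; 4 is symmetric, so its two free ring positions are equivalent and each is ortho to one methoxy group and para to the other, while a polar solvent and darkness suppress benzylic radical bromination.

Step 4
Reactants: 5 [(3-bromo-2,6-dimethoxy-4-methylphenyl)methoxy]triisopropylsilane
Product: 7 2,4-dimethoxy-6-methyl-3-{[(triisopropylsilyl)oxy]methyl}benzoic acid, via aryllithium 6 (not isolated)
Conditions: n-BuLi, THF, −78 °C; CO2; then cold dilute HCl to pH 3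
Reagents that add atoms: carbon dioxide, O=C=O
Why: Bromine–lithium exchange at −78 °C outruns any deprotonation and the aryllithium is carboxylated by CO2; the silyloxymethyl group is meta to lithium, so no silyl shift from oxygen to carbon can occur.

Step 5
Reactants: 7 2,4-dimethoxy-6-methyl-3-{[(triisopropylsilyl)oxy]methyl}benzoic acid
Product: 8 2,4-dimethoxy-6-methyl-3-{[(triisopropylsilyl)oxy]methyl}benzoyl chloride
Conditions: 1-chloro-N,N,2-trimethylprop-1-en-1-amine (Ghosez's reagent), CH2Cl2, 0 °C to rt; volatiles removed, used crude
Reagents that add atoms: 1-chloro-N,N,2-trimethylprop-1-en-1-amine, CC(C)=C(Cl)N(C)C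
Why: Acid chloride formation with an alpha-chloroenamine runs under neutral conditions without HCl, which spares the acid-sensitive benzylic silyl ether.

Step 6
Reactants: 9 2-methylcyclohexane-1,3-dione
Product: 10 3-[(tert-butyldimethylsilyl)oxy]-2-methylcyclohex-2-en-1-one
Conditions: TBSCl, Et3N, CH2Cl2, rt; non-aqueous work-up
Reagents that add atoms: tert-butyldimethylsilyl chloride, CC(C)(C)[Si](C)(C)Cl
Why: O-silylation of the enol form of a cyclic 1,3-dione gives the vinylogous silyl ester; the dione is symmetric, so only one product can form.

Step 7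
Reactants: 10 3-[(tert-butyldimethylsilyl)oxy]-2-methylcyclohex-2-en-1-one; 8 2,4-dimethoxy-6-methyl-3-{[(triisopropylsilyl)oxy]methyl}benzoyl chloride
Product: 12 5-[(tert-butyldimethylsilyl)oxy]-6-methylcyclohexa-1,5-dien-1-yl 2,4-dimethoxy-6-methyl-3-{[(triisopropylsilyl)oxy]methyl}benzoate, via potassium dienolate 11 (not isolated)
Conditions: KN(SiMe3)2, THF, −78 °C; then 8, THF/DMPU, −78 to 0 °C; pH 7 buffer
Reagents that add atoms: none
Why: Kinetic alpha'-deprotonation of a 3-silyloxy enone by a hindered amide base gives the cross-conjugated dienolate, as in the preparation of 1,3-bis(silyloxy)cyclohexadienes, and a dissociated potassium enolate reacts with a hard, hindered aroyl chloride at oxygen (enolate O-acylation to an enol ester).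

Step 8
Reactants: 13 but-2-ynoic acid
Product: 14 allyl but-2-ynoate
Conditions: allyl bromide, KHCO3, DMF, rt
Reagents that add atoms: allyl bromide, C=CCBr
Why: SN2 O-alkylation of the carboxylate; the weak base avoids isomerization of the alkyne to the allene.

Step 9
Reactants: 12 5-[(tert-butyldimethylsilyl)oxy]-6-methylcyclohexa-1,5-dien-1-yl 2,4-dimethoxy-6-methyl-3-{[(triisopropylsilyl)oxy]methyl}benzoate; 14 allyl but-2-ynoate
Product: 16 allyl 2-[(tert-butyldimethylsilyl)oxy]-4-[(2,4-dimethoxy-6-methyl-3-{[(triisopropylsilyl)oxy]methyl}benzoyl)oxy]-3,6-dimethylbenzoate, via bicyclo[2.2.2]octadiene cycloadduct 15 (not isolated)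
Conditions: 14 (4 equiv), BHT (cat.), o-xylene (minimal), sealed tube, 160 °C
Reagents that add atoms: none
Why: The reaction is a thermal, concerted [4+2] cycloaddition of normal electron demand between the ring-held s-cis diene C2'=C3'–C4'=C5' of 12 and the triple bond of 14, forming C1'–C2' and C5'–C6' and closing the six-membered carbocycle of ring B as the bicyclo[2.2.2]octa-2,5-diene 15. A retro-[4+2] then expels the saturated two-carbon bridge as ethylene, which is irreversible because the product is aromatic. The closest known reaction type is the Alder–Rickert synthesis of salicylates and orsellinates from 1-silyloxycyclohexa-1,3-dienes and alkynoates, but-2-ynoates included. The ring closes by intermolecular cycloaddition, with both bonds made in one step across the diene termini. The only stereocentres formed are the two bridgeheads of 15, which are fixed relative to each other by the bicycle and erased on aromatization, so no stereocontrol is needed. The selectivity that matters is regiochemical: the silyloxy group on the terminus C2' and the acyloxy group on C4' both put the largest HOMO coefficient on C5', which joins the methyl-bearing beta carbon of the ynoate, so C2' joins the ester-bearing carbon and the silyloxy group ends ortho to the ester. Chemoselectivity rests on the allyl alkene being an unactivated dienophile and on the neutral medium, in which the enol ester, both silyl ethers and the allyl ester should persist; the excess of 14 with little solvent compensates for the lower reactivity of a beta-methyl ynoate.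

Step 10
Reactants: 16 allyl 2-[(tert-butyldimethylsilyl)oxy]-4-[(2,4-dimethoxy-6-methyl-3-{[(triisopropylsilyl)oxy]methyl}benzoyl)oxy]-3,6-dimethylbenzoate
Product: 17 allyl 2-hydroxy-4-{[3-(hydroxymethyl)-2,4-dimethoxy-6-methylbenzoyl]oxy}-3,6-dimethylbenzoate
Conditions: HF·pyridine, excess pyridine, THF, 0 °C to rt
Reagents that add atoms: none
Why: Fluoride-mediated cleavage of an aryl and a primary alkyl silyl ether; the pyridine buffer keeps the medium too weakly acidic to ionize the benzylic alcohol or disturb the depside and allyl esters.

Step 11
Reactants: 17 allyl 2-hydroxy-4-{[3-(hydroxymethyl)-2,4-dimethoxy-6-methylbenzoyl]oxy}-3,6-dimethylbenzoate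
Product: 18 2-hydroxy-4-{[3-(hydroxymethyl)-2,4-dimethoxy-6-methylbenzoyl]oxy}-3,6-dimethylbenzoic acid
Conditions: Pd(PPh3)4 (5 mol %), morpholine, THF, 0 °C to rt; NaH2PO4 buffer (pH 4) work-up
Reagents that add atoms: none
Why: Tsuji–Trost deallylation: zerovalent palladium ionizes the allyl ester to an allyl complex of divalent palladium that morpholine captures, freeing the acid at room temperature under near-neutral conditions that leave the hindered aryl ester and the benzylic alcohol alone.

## Compound list

1 | 3,5-dimethoxytoluene | COc1cc(C)cc(OC)c1 | starting material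
2 | (2,6-dimethoxy-4-methylphenyl)lithium | COc1cc(C)cc(OC)c1[Li] | intermediate
3 | (2,6-dimethoxy-4-methylphenyl)methanol | COc1cc(C)cc(OC)c1CO | intermediate
4 | [(2,6-dimethoxy-4-methylphenyl)methoxy]triisopropylsilane | COc1cc(C)cc(OC)c1CO[Si](C(C)C)(C(C)C)C(C)C | intermediate
5 | [(3-bromo-2,6-dimethoxy-4-methylphenyl)methoxy]triisopropylsilane | COc1cc(C)c(Br)c(OC)c1CO[Si](C(C)C)(C(C)C)C(C)C | intermediate
6 | (2,4-dimethoxy-6-methyl-3-{[(triisopropylsilyl)oxy]methyl}phenyl)lithium | COc1cc(C)c([Li])c(OC)c1CO[Si](C(C)C)(C(C)C)C(C)C | intermediate
7 | 2,4-dimethoxy-6-methyl-3-{[(triisopropylsilyl)oxy]methyl}benzoic acid | COc1cc(C)c(C(=O)O)c(OC)c1CO[Si](C(C)C)(C(C)C)C(C)C | intermediate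
8 | 2,4-dimethoxy-6-methyl-3-{[(triisopropylsilyl)oxy]methyl}benzoyl chloride | COc1cc(C)c(C(Cl)=O)c(OC)c1CO[Si](C(C)C)(C(C)C)C(C)C | intermediate
9 | 2-methylcyclohexane-1,3-dione | CC1C(=O)CCCC1=O | starting material
10 | 3-[(tert-butyldimethylsilyl)oxy]-2-methylcyclohex-2-en-1-one | CC1=C(O[Si](C)(C)C(C)(C)C)CCCC1=O | intermediate
11 | potassium 5-[(tert-butyldimethylsilyl)oxy]-6-methylcyclohexa-1,5-dien-1-olate | CC1=C(O[Si](C)(C)C(C)(C)C)CCC=C1[O-].[K+] | intermediate
12 | 5-[(tert-butyldimethylsilyl)oxy]-6-methylcyclohexa-1,5-dien-1-yl 2,4-dimethoxy-6-methyl-3-{[(triisopropylsilyl)oxy]methyl}benzoate | CC1=C(O[Si](C)(C)C(C)(C)C)CCC=C1OC(=O)c1c(C)cc(OC)c(CO[Si](C(C)C)(C(C)C)C(C)C)c1OC | intermediate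
13 | but-2-ynoic acid | CC#CC(=O)O | starting material
14 | allyl but-2-ynoate | CC#CC(=O)OCC=C | intermediate
15 | racemic allyl 1-[(tert-butyldimethylsilyl)oxy]-5-[(2,4-dimethoxy-6-methyl-3-{[(triisopropylsilyl)oxy]methyl}benzoyl)oxy]-3,6-dimethylbicyclo[2.2.2]octa-2,5-diene-2-carboxylate (bridgeheads fixed by the bicycle; one enantiomer drawn) | C=CCOC(=O)C1=C(C)[C@@H]2CC[C@@]1(O[Si](C)(C)C(C)(C)C)C(C)=C2OC(=O)c1c(C)cc(OC)c(CO[Si](C(C)C)(C(C)C)C(C)C)c1OC | intermediate
16 | allyl 2-[(tert-butyldimethylsilyl)oxy]-4-[(2,4-dimethoxy-6-methyl-3-{[(triisopropylsilyl)oxy]methyl}benzoyl)oxy]-3,6-dimethylbenzoate | C=CCOC(=O)c1c(C)cc(OC(=O)c2c(C)cc(OC)c(CO[Si](C(C)C)(C(C)C)C(C)C)c2OC)c(C)c1O[Si](C)(C)C(C)(C)C | intermediate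
17 | allyl 2-hydroxy-4-{[3-(hydroxymethyl)-2,4-dimethoxy-6-methylbenzoyl]oxy}-3,6-dimethylbenzoate | C=CCOC(=O)c1c(C)cc(OC(=O)c2c(C)cc(OC)c(CO)c2OC)c(C)c1O | intermediate
18 | 2-hydroxy-4-{[3-(hydroxymethyl)-2,4-dimethoxy-6-methylbenzoyl]oxy}-3,6-dimethylbenzoic acid | COc1cc(C)c(C(=O)Oc2cc(C)c(C(=O)O)c(O)c2C)c(OC)c1CO | target

## Step count and risks

Total steps: 11. Longest linear sequence: 9 steps (steps 1, 2, 3, 4, 5, 7, 9, 10, 11).

**Step 9 (key step).**
- Risk: the cycloaddition may be too slow, because the beta-methyl group lowers the reactivity of the ynoate and an acyloxy group donates less than a silyloxy group. At the temperature then needed the diene can isomerize by 1,5-hydrogen shift or lose its silyl group to traces of water before it reacts, and some regiochemical leakage is possible.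
- Fallback: sets out from 10 and 8 and returns at 16, using the more electron-rich diene of the established reaction and making the ester afterwards. Enone 10 is deprotonated with LiN(iPr)2 and trapped with TMSCl to give tert-butyldimethyl({2-methyl-3-[(trimethylsilyl)oxy]cyclohexa-1,3-dien-1-yl}oxy)silane F1. Heating F1 with 14 gives, through the cycloadduct racemic allyl 1-[(tert-butyldimethylsilyl)oxy]-3,6-dimethyl-5-[(trimethylsilyl)oxy]bicyclo[2.2.2]octa-2,5-diene-2-carboxylate F2 and loss of ethylene, allyl 2-[(tert-butyldimethylsilyl)oxy]-3,6-dimethyl-4-[(trimethylsilyl)oxy]benzoate F3. Methanol with a trace of citric acid removes only the aryl trimethylsilyl ether to give allyl 2-[(tert-butyldimethylsilyl)oxy]-4-hydroxy-3,6-dimethylbenzoate F4. Its sodium phenoxide (NaH, THF) is acylated with 8 to give 16.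

**Step 7.**
- Risk: acylation at carbon C6 in place of oxygen, or proton transfer to the extended dienolate while the hindered acid chloride reacts slowly, giving the wrong diene. Migration of the silyl group between the two oxygens of the dienolate would exchange the roles of O2' and O4'.
- Fallback: sets out from 7 and 10 and returns at 12. Acid 7 is converted with cyanuric fluoride and pyridine into 2,4-dimethoxy-6-methyl-3-{[(triisopropylsilyl)oxy]methyl}benzoyl fluoride F5. This is combined with the dienol silyl ether F1 described under step 9 and a catalytic amount of tetrabutylammonium fluoride, the known fluoride-catalysed O-acylation of enol silyl ethers by acyl fluorides. The trimethylsilyl group leaves as its fluoride and 12 forms.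

**Step 10.**
- Risk: ionization of the benzylic C–O bond between the two methoxy groups in the acidic fluoride medium, or incomplete cleavage of the primary triisopropylsilyl ether under conditions mild enough to prevent this.
- Fallback: sets out from 16 and returns at 18, reversing the order of unmasking so that the benzylic alcohol is freed last and without acid. The allyl ester is cleaved first with Pd(PPh3)4 and morpholine to give 2-[(tert-butyldimethylsilyl)oxy]-4-[(2,4-dimethoxy-6-methyl-3-{[(triisopropylsilyl)oxy]methyl}benzoyl)oxy]-3,6-dimethylbenzoic acid F6. Both silyl groups are then removed with tetrabutylammonium fluoride buffered with acetic acid.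

**Step 11.**
- Risk: aminolysis of the depside ester by morpholine if the allyl transfer from the chelated salicylate is slow, and decarboxylation of the product during work-up.
- Fallback: sets out from 13 and 12 and returns at 18, replacing the allyl ester by a benzyl ester so that no amine is needed. Acid 13 is alkylated with benzyl bromide and KHCO3 to give benzyl but-2-ynoate F7. Heating F7 with 12 gives, through the cycloadduct racemic benzyl 1-[(tert-butyldimethylsilyl)oxy]-5-[(2,4-dimethoxy-6-methyl-3-{[(triisopropylsilyl)oxy]methyl}benzoyl)oxy]-3,6-dimethylbicyclo[2.2.2]octa-2,5-diene-2-carboxylate F8 and loss of ethylene, benzyl 2-[(tert-butyldimethylsilyl)oxy]-4-[(2,4-dimethoxy-6-methyl-3-{[(triisopropylsilyl)oxy]methyl}benzoyl)oxy]-3,6-dimethylbenzoate F9. HF·pyridine gives benzyl 2-hydroxy-4-{[3-(hydroxymethyl)-2,4-dimethoxy-6-methylbenzoyl]oxy}-3,6-dimethylbenzoate F10. Brief hydrogenolysis (H2, Pd/C, ethyl acetate, neutral) then gives 18, the benzyl ester being cleaved much faster than the free benzylic alcohol.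

**Step 1.**
- Risk: incomplete hydroxymethylation, because paraformaldehyde depolymerizes slowly in a heterogeneous mixture and the aryllithium is protonated instead.
- Fallback: sets out from 1 and returns at 3. Aryllithium 2 is quenched with DMF to give 2,6-dimethoxy-4-methylbenzaldehyde F11, which is reduced with NaBH4 in methanol to 3.

## Further compounds

F1 | step 9 | tert-butyldimethyl({2-methyl-3-[(trimethylsilyl)oxy]cyclohexa-1,3-dien-1-yl}oxy)silane | CC1=C(O[Si](C)(C)C(C)(C)C)CCC=C1O[Si](C)(C)C
F2 | step 9 | racemic allyl 1-[(tert-butyldimethylsilyl)oxy]-3,6-dimethyl-5-[(trimethylsilyl)oxy]bicyclo[2.2.2]octa-2,5-diene-2-carboxylate | C=CCOC(=O)C1=C(C)[C@@H]2CC[C@@]1(O[Si](C)(C)C(C)(C)C)C(C)=C2O[Si](C)(C)C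
F3 | step 9 | allyl 2-[(tert-butyldimethylsilyl)oxy]-3,6-dimethyl-4-[(trimethylsilyl)oxy]benzoate | C=CCOC(=O)c1c(C)cc(O[Si](C)(C)C)c(C)c1O[Si](C)(C)C(C)(C)C
F4 | step 9 | allyl 2-[(tert-butyldimethylsilyl)oxy]-4-hydroxy-3,6-dimethylbenzoate | C=CCOC(=O)c1c(C)cc(O)c(C)c1O[Si](C)(C)C(C)(C)C
F5 | step 7 | 2,4-dimethoxy-6-methyl-3-{[(triisopropylsilyl)oxy]methyl}benzoyl fluoride | COc1cc(C)c(C(F)=O)c(OC)c1CO[Si](C(C)C)(C(C)C)C(C)C
F6 | step 10 | 2-[(tert-butyldimethylsilyl)oxy]-4-[(2,4-dimethoxy-6-methyl-3-{[(triisopropylsilyl)oxy]methyl}benzoyl)oxy]-3,6-dimethylbenzoic acid | OC(=O)c1c(C)cc(OC(=O)c2c(C)cc(OC)c(CO[Si](C(C)C)(C(C)C)C(C)C)c2OC)c(C)c1O[Si](C)(C)C(C)(C)C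
F7 | step 11 | benzyl but-2-ynoate | CC#CC(=O)OCc1ccccc1
F8 | step 11 | racemic benzyl 1-[(tert-butyldimethylsilyl)oxy]-5-[(2,4-dimethoxy-6-methyl-3-{[(triisopropylsilyl)oxy]methyl}benzoyl)oxy]-3,6-dimethylbicyclo[2.2.2]octa-2,5-diene-2-carboxylate | O=C(OCc1ccccc1)C1=C(C)[C@@H]2CC[C@@]1(O[Si](C)(C)C(C)(C)C)C(C)=C2OC(=O)c1c(C)cc(OC)c(CO[Si](C(C)C)(C(C)C)C(C)C)c1OC
F9 | step 11 | benzyl 2-[(tert-butyldimethylsilyl)oxy]-4-[(2,4-dimethoxy-6-methyl-3-{[(triisopropylsilyl)oxy]methyl}benzoyl)oxy]-3,6-dimethylbenzoate | O=C(OCc1ccccc1)c1c(C)cc(OC(=O)c2c(C)cc(OC)c(CO[Si](C(C)C)(C(C)C)C(C)C)c2OC)c(C)c1O[Si](C)(C)C(C)(C)C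
F10 | step 11 | benzyl 2-hydroxy-4-{[3-(hydroxymethyl)-2,4-dimethoxy-6-methylbenzoyl]oxy}-3,6-dimethylbenzoate | O=C(OCc1ccccc1)c1c(C)cc(OC(=O)c2c(C)cc(OC)c(CO)c2OC)c(C)c1O
F11 | step 1 | 2,6-dimethoxy-4-methylbenzaldehyde | COc1cc(C)cc(OC)c1C=O
A1 | alternative 1 | tert-butyl acetoacetate | CC(=O)CC(=O)OC(C)(C)C
A2 | alternative 1 | ethyl crotonate | C/C=C/C(=O)OCC
A3 | alternative 1 | racemic tert-butyl trans-6-methyl-2,4-dioxocyclohexane-1-carboxylate | C[C@@H]1CC(=O)CC(=O)[C@H]1C(=O)OC(C)(C)C
A4 | alternative 1 | 2,4-dimethoxy-6-methylbenzoic acid | COc1cc(C)c(C(=O)O)c(OC)c1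
A5 | alternative 2 | benzyl 2-(benzyloxy)-4-{[(2E)-5-diazo-3-methyl-4-oxopent-2-enoyl]oxy}-3,6-dimethylbenzoate | [N-]=[N+]=CC(=O)/C(C)=C/C(=O)Oc1cc(C)c(C(=O)OCc2ccccc2)c(OCc2ccccc2)c1C
A6 | alternative 2 | 1-methoxy-3-[(triisopropylsilyl)oxy]prop-1-yne | COC#CCO[Si](C(C)C)(C(C)C)C(C)C
A7 | alternative 2 | benzyl 2-(benzyloxy)-4-[(2-hydroxy-4-methoxy-6-methyl-3-{[(triisopropylsilyl)oxy]methyl}benzoyl)oxy]-3,6-dimethylbenzoate | COc1cc(C)c(C(=O)Oc2cc(C)c(C(=O)OCc3ccccc3)c(OCc3ccccc3)c2C)c(O)c1CO[Si](C(C)C)(C(C)C)C(C)C
A8 | alternative 2 | benzyl 2-(benzyloxy)-4-hydroxy-3,6-dimethylbenzoate | Cc1cc(O)c(C)c(OCc2ccccc2)c1C(=O)OCc1ccccc1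
A9 | alternative 3 | 3-iodo-2,6-dimethoxy-4-methylbenzaldehyde | COc1cc(C)c(I)c(OC)c1C=O
A10 | alternative 3 | tert-butyl 2,4-dihydroxy-3,6-dimethylbenzoate | Cc1cc(O)c(C)c(O)c1C(=O)OC(C)(C)C
A11 | alternative 3 | tert-butyl 4-[(3-formyl-2,4-dimethoxy-6-methylbenzoyl)oxy]-2-hydroxy-3,6-dimethylbenzoate | COc1cc(C)c(C(=O)Oc2cc(C)c(C(=O)OC(C)(C)C)c(O)c2C)c(OC)c1C=O
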